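## Retrosynthetic overview

1. Feature: in ring A, C8a (bearing the pyranone oxygen O1) and C4a (bearing the C4 carbonyl) are direct neighbours. C4a is flanked by the C5 methoxy group and C8a by C8–H. A 3-alkoxy-substituted aryne (C4a≡C8a) leaves exactly this pattern when it picks up an oxygen nucleophile and an acyl carbon.
2. Key disconnection: C8a–O1 and C4a–C4 are cut together. This gives a ring A silylaryl triflate and a ring B arylpropiolic acid that already holds C2, C3, C4 and the (S)-configured side chain. Electrophilic acylation of the matching phenol would face two similar ortho sites, whereas the aryne has a single polarity.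
3. Fragments: the triflate comes from 2,3-dimethoxyphenol through the mirror-symmetric hydroquinone (monobenzylation, carbamate-directed C-silylation). The acid comes from (R)-3-bromo-2-methylpropan-1-ol (source of the stereocentre), 2-methoxybenzyl chloride and propiolic acid.
4. Ring order: rings A and B are bought as arenes. Ring C is the only ring made, by 6-endo closure O1–C2 of the hydroxy ynone after the key step. C3 hydroxylation with a dioxirane and a double hydrogenolysis finish the synthesis.

Key step: step 11

Remark: flavone numbering (O1, C2–C4, C4a, C5–C8, C8a) is used for the late compounds. The commercial bromo alcohol is assumed enantiopure. No step makes or breaks a bond at its stereocentre. The descriptor changes from R to S in step 8 only because CH2Br is replaced by the lower-ranked CH2CH2Ar group.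

## Ring A fragment

Step 1
Reactants: 1 2,3-dimethoxyphenol
Product: 2 2,3-dimethoxy-1,4-benzoquinone
Conditions: ON(SO3K)2 (2.2 equiv), KH2PO4, H2O/acetone, rt
Reagents that add atoms: potassium nitrosodisulfonate (Fremy's salt), [K+].[K+].[O-]S(=O)(=O)N([O])S(=O)(=O)[O-]
Why: Teuber oxidation, in which one equivalent of the nitroxyl radical removes the phenolic hydrogen and a second delivers oxygen to the free para carbon, so a phenol with an open para position should go to the para-quinone.

Step 2
Reactants: 2 2,3-dimethoxy-1,4-benzoquinone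
Product: 3 2,3-dimethoxybenzene-1,4-diol
Conditions: Na2S2O4, EtOAc/H2O, rt
Reagents that add atoms: none
Why: Dithionite reduction of a quinone is a fast two-electron, two-proton transfer, nothing else in 2 is reducible, and the product is a mirror-symmetric hydroquinone.

Step 3
Reactants: 3 2,3-dimethoxybenzene-1,4-diol
Product: 4 4-(benzyloxy)-2,3-dimethoxyphenol
Conditions: BnBr (0.9 equiv), K2CO3 (1.0 equiv), DMF, Ar, rt
Reagents that add atoms: benzyl bromide, BrCc1ccccc1
Why: Williamson etherification in which the two hydroxyl groups are equivalent by symmetry, so only the degree of alkylation needs control, which a deficit of benzyl bromide provides, and unreacted 3 and the bis-ether are removed by chromatography.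

Step 4
Reactants: 4 4-(benzyloxy)-2,3-dimethoxyphenol
Product: 5 4-(benzyloxy)-2,3-dimethoxyphenyl N-isopropylcarbamate
Conditions: i-PrNCO, Et3N (cat.), CH2Cl2, rt
Reagents that add atoms: isopropyl isocyanate, CC(C)N=C=O
Why: Base-catalysed addition of a phenol to an isocyanate gives a secondary O-aryl carbamate, which is a strong directing group for metalation and can later be removed under mild base.

Step 5
Reactants: 5 4-(benzyloxy)-2,3-dimethoxyphenyl N-isopropylcarbamate
Product: 9 4-(benzyloxy)-2,3-dimethoxy-6-(trimethylsilyl)phenyl N-isopropylcarbamate, via N-TBS carbamate 6 (not isolated), via C6 aryllithium 7 (not isolated), via N-TBS C6-TMS carbamate 8 (not isolated)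
Conditions: TBSOTf, TMEDA, Et2O, 0 °C to rt; n-BuLi, TMEDA, −78 °C; TMSCl, −78 °C to rt; aq NaHSO4
Reagents that add atoms: chlorotrimethylsilane, C[Si](C)(C)Cl; TBSOTf, CC(C)(C)[Si](C)(C)OS(=O)(=O)C(F)(F)F (its silyl group is held only in 6 to 8 and is lost on work-up); n-butyllithium, [Li]CCCC (its lithium is held only in 7)
Why: Directed ortho-metalation, in which temporary N-silylation masks the N–H, the carbamate carbonyl guides n-BuLi to C6–H (the only hydrogen ortho to it), TMSCl traps the aryllithium at −78 °C before an anionic ortho-Fries shift can begin, and the acidic work-up cleaves only the N–Si bond.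

Step 6
Reactants: 9 4-(benzyloxy)-2,3-dimethoxy-6-(trimethylsilyl)phenyl N-isopropylcarbamate
Product: 11 4-(benzyloxy)-2,3-dimethoxy-6-(trimethylsilyl)phenyl trifluoromethanesulfonate, via silylphenol 10 (not isolated)
Conditions: DBU, Et2NH, MeCN, 40 °C; then PhNTf2, rt
Reagents that add atoms: N-phenylbis(trifluoromethanesulfonimide), O=S(=O)(N(c1ccccc1)S(=O)(=O)C(F)(F)F)C(F)(F)F
Why: E1cB cleavage of the secondary carbamate by DBU releases isopropyl isocyanate, which Et2NH scavenges as a urea, and the phenoxide is sulfonylated in the same flask by the mild triflyl donor, so the acid- and base-sensitive ortho-silylphenol never has to be handled.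

## Ring B fragment

Step 7
Reactants: 12 (R)-3-bromo-2-methylpropan-1-ol
Product: 13 (R)-[(3-bromo-2-methylpropoxy)methyl]benzene
Conditions: BnOC(=NH)CCl3, TfOH (cat.), cyclohexane/CH2Cl2, 0 °C to rt
Reagents that add atoms: benzyl 2,2,2-trichloroacetimidate, N=C(OCc1ccccc1)C(Cl)(Cl)Cl
Why: Acid-catalysed O-benzylation with the trichloroacetimidate avoids an alkoxide, which could displace or eliminate the bromide, and leaves the stereocentre untouched.

Step 8
Reactants: 13 (R)-[(3-bromo-2-methylpropoxy)methyl]benzene; 14 2-methoxybenzyl chloride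
Product: 16 1-[(3S)-4-(benzyloxy)-3-methylbutyl]-2-methoxybenzene, via 2-methoxybenzylmagnesium chloride 15 (not isolated)
Conditions: Mg, THF, 0 °C (slow addition of 14); then 13, Li2CuCl4 (5 mol %), NMP, THF, 0 °C to rt
Reagents that add atoms: magnesium, [Mg] (held only in 15)
Why: Kochi-type copper-catalysed sp3–sp3 coupling of a Grignard reagent with a primary alkyl bromide forms the bond at the CH2 next to the stereocentre, so the configuration is carried over unchanged, and slow formation of the benzylic Grignard reagent limits Wurtz dimerisation.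

Step 9
Reactants: 16 1-[(3S)-4-(benzyloxy)-3-methylbutyl]-2-methoxybenzene
Product: 17 2-[(3S)-4-(benzyloxy)-3-methylbutyl]-4-iodo-1-methoxybenzene
Conditions: NIS, TFA (cat.), MeCN, rt, dark
Reagents that add atoms: N-iodosuccinimide, O=C1CCC(=O)N1I
Why: Electrophilic aromatic iodination is directed by the methoxy group to its free para position, the unactivated phenyl ring of the benzyl ether does not react, and the iodide is chosen so that the next coupling can run near room temperature.

Step 10
Reactants: 17 2-[(3S)-4-(benzyloxy)-3-methylbutyl]-4-iodo-1-methoxybenzene; 18 propiolic acid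
Product: 19 3-{3-[(3S)-4-(benzyloxy)-3-methylbutyl]-4-methoxyphenyl}prop-2-ynoic acid
Conditions: Pd(PPh3)4 (5 mol %), DBU (2.5 equiv), DMSO, 35 °C; then 1 M HCl
Reagents that add atoms: none
Why: Copper-free Sonogashira coupling of propiolic acid as its DBU carboxylate, in which zerovalent palladium inserts into the carbon–iodine bond at 35 °C, below the temperature at which the alkynoic acid loses CO2, and leaving out copper removes the usual decarboxylation catalyst.

## Union and completion

Step 11
Reactants: 11 4-(benzyloxy)-2,3-dimethoxy-6-(trimethylsilyl)phenyl trifluoromethanesulfonate; 19 3-{3-[(3S)-4-(benzyloxy)-3-methylbutyl]-4-methoxyphenyl}prop-2-ynoic acid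
Product: 21 1-[4-(benzyloxy)-6-hydroxy-2,3-dimethoxyphenyl]-3-{3-[(3S)-4-(benzyloxy)-3-methylbutyl]-4-methoxyphenyl}prop-2-yn-1-one, via ring A aryne 20 (not isolated)
Conditions: CsF (4 equiv), 11 (1.5 equiv), THF (0.04 M in 19), 125 °C, sealed tube
Reagents that add atoms: none
Why: Fluoride removes the silyl group of 11 and triflate leaves, giving aryne 20 (C4a≡C8a); the caesium carboxylate of 19 adds through oxygen to C8a, and the aryl anion formed at C4a attacks the adjacent ester carbonyl (4-exo-trig) to give a benzoxetene alkoxide, whose C–O bond breaks to leave the C8a phenoxide and the C4a–C4 aryl ketone. This is the known formal insertion of arynes into the C–O bond of carboxylic acids, which gives ortho-hydroxyaryl ketones in hot THF, arylpropiolic acids included, and whose competitor is plain O-arylation to the aryl ester. No ring persists, because the four-membered ring is only a transit point, and no stereocentre is formed, the remote (S) centre being inert to CsF. The step needs regiocontrol of the addition, which comes from the C5 methoxy group next to C4a: it withdraws inductively and distorts the aryne, so the nucleophile enters at the remote C8a beside C8–H and the negative charge develops at C4a. The step also needs acyl transfer to outrun protonation of the aryl anion, which is favoured by an aprotic solvent, high temperature, high dilution and slow release of the aryne by sparingly soluble CsF. The Z conformation of the aryl ester turns the alkyne carbons away from the anion, so only the carbonyl carbon lies within reach.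

Step 12
Reactants: 21 1-[4-(benzyloxy)-6-hydroxy-2,3-dimethoxyphenyl]-3-{3-[(3S)-4-(benzyloxy)-3-methylbutyl]-4-methoxyphenyl}prop-2-yn-1-one
Product: 22 7-(benzyloxy)-2-{3-[(3S)-4-(benzyloxy)-3-methylbutyl]-4-methoxyphenyl}-5,6-dimethoxy-4H-chromen-4-one
Conditions: DMAP (20 mol %), DMF, 40 °C
Reagents that add atoms: none
Why: Nucleophilic amine catalysis, in which DMAP adds to C2 of the ynone, the C8a hydroxyl attacks the same carbon and expels DMAP (addition–elimination, 6-endo), so the 5-exo path seen with plain base is closed, and any material that already cyclised to the pyranone in the hot CsF medium of step 11 is the same compound 22.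

Step 13
Reactants: 22 7-(benzyloxy)-2-{3-[(3S)-4-(benzyloxy)-3-methylbutyl]-4-methoxyphenyl}-5,6-dimethoxy-4H-chromen-4-one
Product: 24 7-(benzyloxy)-2-{3-[(3S)-4-(benzyloxy)-3-methylbutyl]-4-methoxyphenyl}-3-hydroxy-5,6-dimethoxy-4H-chromen-4-one, via flavone 2,3-epoxide 23 (not isolated)
Conditions: DMDO, acetone/CH2Cl2, 0 °C; then p-TsOH·H2O (cat.), CH2Cl2, rt
Reagents that add atoms: dimethyldioxirane, CC1(C)OO1
Why: Dioxirane epoxidation of the C2=C3 enol-ether double bond followed by acid-catalysed opening at C2 (cation stabilised by O1 and ring B) and loss of the C3 proton is the known conversion of benzyl-protected flavones into flavonols, and the two transient epoxide centres vanish on aromatisation.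

Step 14
Reactants: 24 7-(benzyloxy)-2-{3-[(3S)-4-(benzyloxy)-3-methylbutyl]-4-methoxyphenyl}-3-hydroxy-5,6-dimethoxy-4H-chromen-4-one
Product: 25 3,7-dihydroxy-2-{3-[(3S)-4-hydroxy-3-methylbutyl]-4-methoxyphenyl}-5,6-dimethoxy-4H-chromen-4-one (CNP0267774.1)
Conditions: H2 (1 atm), Pd/C (10 wt %), EtOAc/MeOH, rt
Reagents that add atoms: none
Why: Catalytic hydrogenolysis cleaves the aryl and the alkyl benzyl ether in one operation, while the methyl ethers, the fully conjugated flavonol core and the stereocentre are not affected at atmospheric pressure.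

## Compound list

1 | 2,3-dimethoxyphenol | COc1cccc(O)c1OC | starting material
2 | 2,3-dimethoxy-1,4-benzoquinone | COC1=C(OC)C(=O)C=CC1=O | intermediate
3 | 2,3-dimethoxybenzene-1,4-diol | COc1c(O)ccc(O)c1OC | intermediate
4 | 4-(benzyloxy)-2,3-dimethoxyphenol | COc1c(O)ccc(OCc2ccccc2)c1OC | intermediate
5 | 4-(benzyloxy)-2,3-dimethoxyphenyl N-isopropylcarbamate | COc1c(OC(=O)NC(C)C)ccc(OCc2ccccc2)c1OC | intermediate
6 | N-(tert-butyldimethylsilyl) derivative of 5 (not isolated) | COc1c(OC(=O)N(C(C)C)[Si](C)(C)C(C)(C)C)ccc(OCc2ccccc2)c1OC | intermediate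
7 | C6-lithiated 6 (not isolated) | COc1c(OC(=O)N(C(C)C)[Si](C)(C)C(C)(C)C)c([Li])cc(OCc2ccccc2)c1OC | intermediate
8 | C6-trimethylsilylated 6 (not isolated) | COc1c(OC(=O)N(C(C)C)[Si](C)(C)C(C)(C)C)c([Si](C)(C)C)cc(OCc2ccccc2)c1OC | intermediate
9 | 4-(benzyloxy)-2,3-dimethoxy-6-(trimethylsilyl)phenyl N-isopropylcarbamate | COc1c(OC(=O)NC(C)C)c([Si](C)(C)C)cc(OCc2ccccc2)c1OC | intermediate
10 | 4-(benzyloxy)-2,3-dimethoxy-6-(trimethylsilyl)phenol (not isolated) | COc1c(O)c([Si](C)(C)C)cc(OCc2ccccc2)c1OC | intermediate
11 | 4-(benzyloxy)-2,3-dimethoxy-6-(trimethylsilyl)phenyl trifluoromethanesulfonate | COc1c(OS(=O)(=O)C(F)(F)F)c([Si](C)(C)C)cc(OCc2ccccc2)c1OC | intermediate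
12 | (R)-3-bromo-2-methylpropan-1-ol | BrC[C@H](C)CO | starting material
13 | (R)-[(3-bromo-2-methylpropoxy)methyl]benzene | BrC[C@H](C)COCc1ccccc1 | intermediate
14 | 2-methoxybenzyl chloride | COc1ccccc1CCl | starting material
15 | 2-methoxybenzylmagnesium chloride (not isolated) | COc1ccccc1C[Mg]Cl | intermediate
16 | 1-[(3S)-4-(benzyloxy)-3-methylbutyl]-2-methoxybenzene | COc1ccccc1CC[C@H](C)COCc1ccccc1 | intermediate
17 | 2-[(3S)-4-(benzyloxy)-3-methylbutyl]-4-iodo-1-methoxybenzene | COc1ccc(I)cc1CC[C@H](C)COCc1ccccc1 | intermediate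
18 | propiolic acid | OC(=O)C#C | starting material
19 | 3-{3-[(3S)-4-(benzyloxy)-3-methylbutyl]-4-methoxyphenyl}prop-2-ynoic acid | OC(=O)C#Cc1ccc(OC)c(CC[C@H](C)COCc2ccccc2)c1 | intermediate
20 | 5-(benzyloxy)-3,4-dimethoxy-1,2-didehydrobenzene, ring A aryne (not isolated) | COC1=C(OC)C(OCc2ccccc2)=CC#C1 | intermediate
21 | 1-[4-(benzyloxy)-6-hydroxy-2,3-dimethoxyphenyl]-3-{3-[(3S)-4-(benzyloxy)-3-methylbutyl]-4-methoxyphenyl}prop-2-yn-1-one | COc1ccc(C#CC(=O)c2c(O)cc(OCc3ccccc3)c(OC)c2OC)cc1CC[C@H](C)COCc1ccccc1 | intermediate
22 | 7-(benzyloxy)-2-{3-[(3S)-4-(benzyloxy)-3-methylbutyl]-4-methoxyphenyl}-5,6-dimethoxy-4H-chromen-4-one | COc1ccc(-c2cc(=O)c3c(OC)c(OC)c(OCc4ccccc4)cc3o2)cc1CC[C@H](C)COCc1ccccc1 | intermediate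
23 | 2,3-epoxide of 22, both epoxide faces (not isolated) | COc1ccc(C23OC2C(=O)c4c(O3)cc(OCc5ccccc5)c(OC)c4OC)cc1CC[C@H](C)COCc1ccccc1 | intermediate
24 | 7-(benzyloxy)-2-{3-[(3S)-4-(benzyloxy)-3-methylbutyl]-4-methoxyphenyl}-3-hydroxy-5,6-dimethoxy-4H-chromen-4-one | COc1ccc(-c2oc3cc(OCc4ccccc4)c(OC)c(OC)c3c(=O)c2O)cc1CC[C@H](C)COCc1ccccc1 | intermediate
25 | 3,7-dihydroxy-2-{3-[(3S)-4-hydroxy-3-methylbutyl]-4-methoxyphenyl}-5,6-dimethoxy-4H-chromen-4-one | COc1ccc(-c2oc3cc(O)c(OC)c(OC)c3c(=O)c2O)cc1CC[C@H](C)CO | target

## Step count and risks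

Total step count: 14.
Longest linear sequence: 10 steps (steps 1–6, then 11–14). The ring B branch is 4 steps (7–10) before the union.

**Risk 1, step 11.** Four processes could undermine the step:
- The C4a aryl anion may be protonated before the acyl group has moved.
- The alkynoic acid may lose CO2 at 125 °C.
- The liberated phenoxide may be arylated by a second aryne.
- The phenoxide may close in the 5-exo sense in the basic medium.

The fallback sets out from 11 and 19 and comes back at 21, and it brings in the acyl carbon at the aldehyde level. The aryne is released from 11 with CsF in DMF, which serves as solvent and partner. Formal [2+2] addition across the formamide C=O follows the same polarity control (O to C8a, C to C4a). Ring opening and aqueous hydrolysis should then give 4-(benzyloxy)-6-hydroxy-2,3-dimethoxybenzaldehyde F1. Acid 19 is protodecarboxylated (CuCl cat., Et3N, MeCN, 60 °C) to 2-[(3S)-4-(benzyloxy)-3-methylbutyl]-4-ethynyl-1-methoxybenzene F2. F2 is deprotonated with n-BuLi (THF, −78 °C) and added to F1, whose phenol has been deprotonated beforehand with LiHMDS. This gives 1-[4-(benzyloxy)-6-hydroxy-2,3-dimethoxyphenyl]-3-{3-[(3S)-4-(benzyloxy)-3-methylbutyl]-4-methoxyphenyl}prop-2-yn-1-ol F3 as both carbinol epimers. MnO2 in CH2Cl2 oxidises the carbinol to ynone 21.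

**Risk 2, step 5.** The base may deprotonate the benzylic CH2 of the ether, with Wittig rearrangement following. The carbamoyl group may migrate to C6 (anionic ortho-Fries) if the aryllithium warms up. Incomplete N-silylation may consume base.

The fallback sets out from 4 and comes back at 11, and it replaces C–H metalation by halogen–metal exchange. Amine-catalysed ortho-bromination of the free phenol (NBS, i-Pr2NH cat., CH2Cl2, 0 °C) should give 4-(benzyloxy)-6-bromo-2,3-dimethoxyphenol F4, because the hydroxyl group outranks the ethers as a director. Hexamethyldisilazane in THF at reflux gives [4-(benzyloxy)-6-bromo-2,3-dimethoxyphenoxy]trimethylsilane F5. n-BuLi (THF, −78 °C) triggers bromine–lithium exchange, which is far faster than benzylic deprotonation, and then a retro-Brook O-to-C silyl shift to the lithium salt of 10. Tf2O converts that salt into 11 in the same flask.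

**Risk 3, step 13.** Oxygen transfer to the electron-poor C2=C3 bond may be slow. C–H oxidation at the benzylic ether positions or at the tertiary side-chain carbon, and oxidation of the electron-rich rings, could then compete.

The fallback sets out from 22 and comes back at 24, and it replaces electrophilic oxidation by a deprotonation. Compound 22 is lithiated at C3 with LDA (THF, −78 °C) and quenched with B(OMe)3 to give dimethyl [7-(benzyloxy)-2-{3-[(3S)-4-(benzyloxy)-3-methylbutyl]-4-methoxyphenyl}-5,6-dimethoxy-4-oxo-4H-chromen-3-yl]boronate F6. This is oxidised without isolation (H2O2, AcOH, 0 °C to rt) to flavonol 24.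

## Further compounds

F1 | step 11 | 4-(benzyloxy)-6-hydroxy-2,3-dimethoxybenzaldehyde | O=Cc1c(O)cc(OCc2ccccc2)c(OC)c1OC
F2 | step 11 | 2-[(3S)-4-(benzyloxy)-3-methylbutyl]-4-ethynyl-1-methoxybenzene | C#Cc1ccc(OC)c(CC[C@H](C)COCc2ccccc2)c1
F3 | step 11 | 1-[4-(benzyloxy)-6-hydroxy-2,3-dimethoxyphenyl]-3-{3-[(3S)-4-(benzyloxy)-3-methylbutyl]-4-methoxyphenyl}prop-2-yn-1-ol, both carbinol epimers | COc1ccc(C#CC(O)c2c(O)cc(OCc3ccccc3)c(OC)c2OC)cc1CC[C@H](C)COCc1ccccc1
F4 | step 5 | 4-(benzyloxy)-6-bromo-2,3-dimethoxyphenol | COc1c(O)c(Br)cc(OCc2ccccc2)c1OC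
F5 | step 5 | [4-(benzyloxy)-6-bromo-2,3-dimethoxyphenoxy]trimethylsilane | COc1c(O[Si](C)(C)C)c(Br)cc(OCc2ccccc2)c1OC
F6 | step 13 | dimethyl [7-(benzyloxy)-2-{3-[(3S)-4-(benzyloxy)-3-methylbutyl]-4-methoxyphenyl}-5,6-dimethoxy-4-oxo-4H-chromen-3-yl]boronate | COc1ccc(-c2oc3cc(OCc4ccccc4)c(OC)c(OC)c3c(=O)c2B(OC)OC)cc1CC[C@H](C)COCc1ccccc1
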